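**Retrosynthetic overview**
1. The (Z)-p-coumarate is built last on the C19 oxymethyl group by a Z-selective Horner–Wadsworth–Emmons olefination; the diene comes from a C12 iodide and 2-(buta-1,3-dienyl)magnesium chloride.
2. The C8 carbinol comes from an 8-ketone (equatorial CH2 transfer, then hydride); the C9 side chain comes from decarboxylative allylation of an allyl β-keto ester on the face anti to the C10 methyl.
3. Key disconnection: the C4–C5 and C9–C10 bonds of the trans-decalin lead back to an open-chain epoxy E-alkene allyl β-keto ester; ring A (C1–C5, C10) closes first and ring B (C5–C10) closes last, in one operation.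
4. Enabling feature: the bond shared by both rings, C5–C10, can be an E-alkene lying between an electrophile at C4 (a C3–C4 oxirane that already carries the C19 oxygen) and a nucleophile at C9 (the α-carbon of the C8 carbonyl, whose oxygen ends as the C8 hydroxyl).
5. The precursor is assembled from geranyl chloride, a Still–Gennari phosphonate and allyl acetoacetate; one Sharpless epoxidation supplies all absolute configuration.

Key step: step 7

Remark (assumption): the configuration is taken exactly as written (labdane numbering, 4R,5S,8R,9R,10R): a trans-decalin with the C19 oxymethyl, the C20 methyl and the C8 hydroxyl on one face and H5, C17, C18 and the C9 side chain on the other, so that the C8 hydroxyl and the C9 side chain are trans-diaxial.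

Step 1
Reactants: 1 geranyl chloride, (2E)-1-chloro-3,7-dimethylocta-2,6-diene
Product: 3 (4E)-6-chloro-4-methylhex-4-enal, via secondary ozonide 2 (not isolated)
Conditions: O3 (1.0 equiv), CH2Cl2, −78 °C; then Me2S, −78 °C → rt
Reagents that add atoms: ozone, [O-][O+]=O
Why: Ozonolysis with reductive work-up; the isopropylidene alkene is more electron-rich than the alkene next to the allylic chloride, so one equivalent of ozone should cleave only the distal double bond.

Step 2
Reactants: 3 (4E)-6-chloro-4-methylhex-4-enal; 4 methyl 2-[bis(2,2,2-trifluoroethoxy)phosphoryl]propanoate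
Product: 5 methyl (2Z,6E)-8-chloro-2,6-dimethylocta-2,6-dienoate
Conditions: KN(SiMe3)2, 18-crown-6, THF, −78 °C
Reagents that add atoms: none
Why: Still–Gennari olefination, in which fast elimination from the kinetic adduct of the electron-poor phosphonate should give the Z-trisubstituted enoate (ester cis to the chain), the geometry that later makes C19 axial; the allylic chloride should be inert to the stabilised anion at −78 °C.

Step 3
Reactants: 5 methyl (2Z,6E)-8-chloro-2,6-dimethylocta-2,6-dienoate
Product: 6 (2Z,6E)-8-chloro-2,6-dimethylocta-2,6-dien-1-ol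
Conditions: i-Bu2AlH (2.2 equiv), CH2Cl2, −78 °C
Reagents that add atoms: none
Why: 1,2-Reduction of the conjugated ester by the aluminium hydride should give the allylic alcohol without changing the alkene geometry or touching the allylic chloride.

Step 4
Reactants: 6 (2Z,6E)-8-chloro-2,6-dimethylocta-2,6-dien-1-ol
Product: 7 [(2S,3R)-3-[(3E)-5-chloro-3-methylpent-3-en-1-yl]-2-methyloxiran-2-yl]methanol
Conditions: Ti(OiPr)4, L-(+)-diethyl tartrate, t-BuOOH, 4 Å molecular sieves, CH2Cl2, −20 °C
Reagents that add atoms: tert-butyl hydroperoxide, CC(C)(C)OO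
Why: Sharpless asymmetric epoxidation, which acts only on the alkene of the allylic alcohol; the L-(+)-tartrate complex should deliver oxygen to the face that gives the (2S,3R)-epoxide (C3 R, C4 S in labdane numbering), the source of all absolute configuration.

Step 5
Reactants: 7 [(2S,3R)-3-[(3E)-5-chloro-3-methylpent-3-en-1-yl]-2-methyloxiran-2-yl]methanol
Product: 8 tert-butyl{[(2S,3R)-3-[(3E)-5-chloro-3-methylpent-3-en-1-yl]-2-methyloxiran-2-yl]methoxy}diphenylsilane
Conditions: t-BuPh2SiCl, imidazole, CH2Cl2, 0 °C → rt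
Reagents that add atoms: tert-butyl(chloro)diphenylsilane, CC(C)(C)[Si](Cl)(c1ccccc1)c1ccccc1
Why: Silylation of the primary alcohol gives a bulky, weakly Lewis-basic ether that should survive SnCl4 and keep the C19 oxygen out of the oxirane opening.

Step 6
Reactants: 8 the silyl ether of step 5; 9 allyl acetoacetate (prop-2-en-1-yl 3-oxobutanoate)
Product: 11 prop-2-en-1-yl (6E)-9-[(2R,3S)-3-({[tert-butyl(diphenyl)silyl]oxy}methyl)-3-methyloxiran-2-yl]-7-methyl-3-oxonon-6-enoate, via acetoacetate dianion 10 (not isolated)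
Conditions: 9, NaH, THF, 0 °C; n-BuLi, 0 °C; then 8, 0 °C → rt
Reagents that add atoms: none
Why: γ-Alkylation of an acetoacetate dianion by SN2 displacement of the primary allylic chloride, which should keep the E-geometry of C5=C10; the trisubstituted oxirane is too hindered to open under these conditions.

Step 7
Reactants: 11 the epoxy alkene β-keto ester of step 6
Product: 13 prop-2-en-1-yl (1S,4aS,5R,6R,8aR)-5-({[tert-butyl(diphenyl)silyl]oxy}methyl)-6-hydroxy-5,8a-dimethyl-2-oxodecahydronaphthalene-1-carboxylate, via ring-A cyclohexyl cation 12 (not isolated)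
Conditions: SnCl4 (2.5 equiv), CH2Cl2, −78 → −30 °C; aq. NaHCO3
Reagents that add atoms: none
Why: SnCl4 binds the oxirane and the β-keto ester; the C5=C10 π-bond opens the oxirane at its tertiary carbon C4 with inversion, the C10 cation is captured by the α-carbon C9 of the tin-chelated enol, and loss of the C9 proton completes a net isomerisation (cation–olefin polycyclisation of an epoxy alkene with a 1,3-dicarbonyl enol terminator, the biomimetic epoxy-polyene reaction type). Ring A closes first by a 6-endo-trig attack of the alkene (exo-tet at the oxirane carbon); ring B closes last by a 6-endo-trig attack on the enol C8=C9. C4 is set by SN2-type inversion of the oxirane carbon, so the oxymethyl group that was cis to the chain should become axial and cis to C20 while the C3 oxygen stays equatorial. C5 and C10 are set by antiperiplanar addition across the E-alkene in a chair–chair fold, which should give the trans ring fusion, and the absolute sense of all three follows from the oxirane of step 4; C9 forms with the ester equatorial but is enolisable and is reset in step 10. The step needs ionisation at C4 and not C3 (tertiary against secondary carbon), C- and not O-alkylation of the enol (a cyclic enol ether can re-ionise under SnCl4, so the C-alkylated ketone is the expected end point) and a chair fold of ring A (the equatorial C3–O–Sn group and the E-alkene favour it).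

Step 8
Reactants: 13 the bicyclic hydroxy β-keto ester of step 7
Product: 14 prop-2-en-1-yl (1S,4aS,5R,6R,8aR)-5-({[tert-butyl(diphenyl)silyl]oxy}methyl)-6-[(1H-imidazol-1-ylcarbonothioyl)oxy]-5,8a-dimethyl-2-oxodecahydronaphthalene-1-carboxylate
Conditions: 1,1'-thiocarbonyldiimidazole, DMAP (cat.), ClCH2CH2Cl, 70 °C
Reagents that add atoms: 1,1'-thiocarbonyldiimidazole, S=C(n1ccnc1)n1ccnc1
Why: Thioacylation of the only free hydroxyl group (the equatorial C3 alcohol) prepares the Barton–McCombie deoxygenation that removes the control element left by the oxirane.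

Step 9
Reactants: 14 the imidazolyl thiocarbonate of step 8
Product: 15 prop-2-en-1-yl (1S,4aS,5R,8aR)-5-({[tert-butyl(diphenyl)silyl]oxy}methyl)-5,8a-dimethyl-2-oxodecahydronaphthalene-1-carboxylate
Conditions: Bu3SnH, AIBN (cat.), PhMe, 100 °C
Reagents that add atoms: none
Why: Barton–McCombie radical deoxygenation, in which the stannyl radical adds to C=S and the secondary C3 radical is reduced by the tin hydride; ketone, esters and silyl ether should be inert to the chain.

Step 10
Reactants: 15 the allyl β-keto ester of step 9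
Product: 16 (1R,4aS,5R,8aR)-5-({[tert-butyl(diphenyl)silyl]oxy}methyl)-5,8a-dimethyl-1-(prop-2-en-1-yl)octahydronaphthalen-2(1H)-one
Conditions: Pd(PPh3)4 (5 mol%), THF, rt
Reagents that add atoms: none
Why: Tsuji decarboxylative allylation, in which zerovalent palladium ionises the allyl ester, CO2 is lost to give the enolate at C9 only, and allylation should occur on the face anti to the axial C10 methyl (axial, chair-like alkylation), setting C9 with H9 cis to C20 under neutral conditions that should not epimerise it.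

Step 11
Reactants: 16 the 9-allyl 8-ketone of step 10
Product: 17 (1R,2R,4aS,5R,8aR)-5-({[tert-butyl(diphenyl)silyl]oxy}methyl)-5,8a-dimethyl-1-(prop-2-en-1-yl)octahydro-1H-spiro[naphthalene-2,2'-oxirane]
Conditions: Me3S(O)I, NaH, DMSO, rt → 50 °C
Reagents that add atoms: trimethylsulfoxonium iodide, C[S+](C)(C)=O.[I-]
Why: Corey–Chaykovsky epoxidation with dimethylsulfoxonium methylide, whose addition is reversible, so the methylene should end equatorial, away from the syn-axial C10 methyl, and the epoxide oxygen axial and cis to C20, which fixes C8.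

Step 12
Reactants: 17 the spiro-epoxide of step 11
Product: 18 (1R,2R,4aS,5R,8aR)-5-({[tert-butyl(diphenyl)silyl]oxy}methyl)-2,5,8a-trimethyl-1-(prop-2-en-1-yl)decahydronaphthalen-2-ol
Conditions: LiEt3BH, THF, 0 °C → rt
Reagents that add atoms: none
Why: SN2 hydride opening of the epoxide at its primary carbon turns the oxirane CH2 into the C17 methyl and leaves the C8–O bond, and so the C8 configuration, untouched.

Step 13
Reactants: 18 the allyl tertiary alcohol of step 12
Product: 20 (1R,2R,4aS,5R,8aR)-5-({[tert-butyl(diphenyl)silyl]oxy}methyl)-1-(2-hydroxyethyl)-2,5,8a-trimethyldecahydronaphthalen-2-ol, via secondary ozonide 19 (not isolated)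
Conditions: O3, CH2Cl2, −78 °C; then NaBH4, MeOH, −78 → 0 °C
Reagents that add atoms: ozone, [O-][O+]=O
Why: Ozonolysis of the only alkene with reductive work-up should shorten the allyl group to the two-carbon C11–C12 hydroxyethyl chain.

Step 14
Reactants: 20 the diol of step 13
Product: 21 (1R,2R,4aS,5R,8aR)-5-({[tert-butyl(diphenyl)silyl]oxy}methyl)-1-(2-iodoethyl)-2,5,8a-trimethyldecahydronaphthalen-2-ol
Conditions: I2, PPh3, imidazole, CH2Cl2, 0 °C
Reagents that add atoms: iodine, II
Why: Appel-type iodination should convert only the primary alcohol, because the tertiary C8 hydroxyl does not give a displaceable alkoxyphosphonium salt under these conditions.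

Step 15
Reactants: 21 the iodide of step 14; 22 chloroprene (2-chlorobuta-1,3-diene)
Product: 24 (1R,2R,4aS,5R,8aR)-5-({[tert-butyl(diphenyl)silyl]oxy}methyl)-2,5,8a-trimethyl-1-(3-methylidenepent-4-en-1-yl)decahydronaphthalen-2-ol, via 2-(buta-1,3-dienyl)magnesium chloride 23 (not isolated)
Conditions: 22, Mg, ZnCl2 (cat.), THF, reflux; then 21, Li2CuCl4 (5 mol%), THF, −20 → 0 °C
Reagents that add atoms: none
Why: Copper-catalysed Kumada-type coupling of the primary iodide with the 2-butadienyl Grignard reagent should form the C12–C13 bond and complete the diene chain; the C8 magnesium alkoxide is trans-diaxial to the side chain and should not close a tetrahydrofuran.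

Step 16
Reactants: 24 the diene silyl ether of step 15
Product: 25 (1R,2R,4aS,5R,8aR)-5-(hydroxymethyl)-2,5,8a-trimethyl-1-(3-methylidenepent-4-en-1-yl)decahydronaphthalen-2-ol
Conditions: Bu4NF, THF, rt → 45 °C
Reagents that add atoms: none
Why: Fluoride cleavage of the neopentyl silyl ether should free the C19 alcohol while the diene and the tertiary alcohol stay inert.

Step 17
Reactants: 25 the diene diol of step 16
Product: 26 [(1R,4aR,5R,6R,8aS)-6-hydroxy-1,4a,6-trimethyl-5-(3-methylidenepent-4-en-1-yl)decahydronaphthalen-1-yl]methyl bromoacetate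
Conditions: BrCH2COBr, pyridine, CH2Cl2, −20 °C
Reagents that add atoms: bromoacetyl bromide, BrCC(Br)=O
Why: O-Acylation should be selective for the primary C19 hydroxyl over the hindered tertiary C8 hydroxyl.

Step 18
Reactants: 26 the bromoacetate of step 17
Product: 27 [(1R,4aR,5R,6R,8aS)-6-hydroxy-1,4a,6-trimethyl-5-(3-methylidenepent-4-en-1-yl)decahydronaphthalen-1-yl]methyl (diphenoxyphosphoryl)acetate
Conditions: (PhO)2P(O)H, Et3N, CH2Cl2, 0 °C → rt
Reagents that add atoms: diphenyl phosphite, O=[PH](Oc1ccccc1)Oc1ccccc1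
Why: Michaelis–Becker alkylation of diphenyl phosphite by the α-bromo ester should give the diaryl phosphonoacetate under mild base that leaves the diene and the tertiary alcohol alone.

Step 19
Reactants: 27 the phosphonoacetate of step 18; 28 4-[(tert-butyldimethylsilyl)oxy]benzaldehyde
Product: 29 [(1R,4aR,5R,6R,8aS)-6-hydroxy-1,4a,6-trimethyl-5-(3-methylidenepent-4-en-1-yl)decahydronaphthalen-1-yl]methyl (2Z)-3-{4-[(tert-butyldimethylsilyl)oxy]phenyl}prop-2-enoate
Conditions: NaI, DBU, THF, −78 → 0 °C, exclusion of light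
Reagents that add atoms: none
Why: Z-selective Horner–Wadsworth–Emmons olefination, in which the diaryl phosphonate should eliminate from the kinetic adduct to the (Z)-cinnamate; it is placed late so that the light- and base-sensitive Z-alkene meets no further C–C bond formation.

Step 20
Reactants: 29 the silyl-protected ester of step 19
Product: 30 target CNP0197278.6
Conditions: Bu4NF, AcOH, THF, 0 °C, exclusion of light
Reagents that add atoms: none
Why: Buffered fluoride desilylation of the aryl silyl ether should free the phenol without isomerising the Z-alkene or cleaving the ester.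

**Compound list**
1 | geranyl chloride, (2E)-1-chloro-3,7-dimethylocta-2,6-diene | CC(C)=CCC/C(C)=C/CCl | starting material
2 | 3-[(3E)-5-chloro-3-methylpent-3-en-1-yl]-5,5-dimethyl-1,2,4-trioxolane (secondary ozonide, racemic at the ring carbon, not isolated) | CC1(C)OOC(CC/C(C)=C/CCl)O1 | intermediate
3 | (4E)-6-chloro-4-methylhex-4-enal | O=CCC/C(C)=C/CCl | intermediate
4 | methyl 2-[bis(2,2,2-trifluoroethoxy)phosphoryl]propanoate | COC(=O)C(C)P(=O)(OCC(F)(F)F)OCC(F)(F)F | starting material
5 | methyl (2Z,6E)-8-chloro-2,6-dimethylocta-2,6-dienoate | COC(=O)/C(C)=C\CC/C(C)=C/CCl | intermediate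
6 | (2Z,6E)-8-chloro-2,6-dimethylocta-2,6-dien-1-ol | OC/C(C)=C\CC/C(C)=C/CCl | intermediate
7 | [(2S,3R)-3-[(3E)-5-chloro-3-methylpent-3-en-1-yl]-2-methyloxiran-2-yl]methanol | OC[C@]1(C)O[C@@H]1CC/C(C)=C/CCl | intermediate
8 | tert-butyl{[(2S,3R)-3-[(3E)-5-chloro-3-methylpent-3-en-1-yl]-2-methyloxiran-2-yl]methoxy}diphenylsilane | CC(C)(C)[Si](OC[C@]1(C)O[C@@H]1CC/C(C)=C/CCl)(c1ccccc1)c1ccccc1 | intermediate
9 | allyl acetoacetate, prop-2-en-1-yl 3-oxobutanoate | CC(=O)CC(=O)OCC=C | starting material
10 | sodium lithium dianion of allyl acetoacetate (not isolated) | [Na+].[Li+].[CH2-]C([O-])=CC(=O)OCC=C | intermediate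
11 | prop-2-en-1-yl (6E)-9-[(2R,3S)-3-({[tert-butyl(diphenyl)silyl]oxy}methyl)-3-methyloxiran-2-yl]-7-methyl-3-oxonon-6-enoate | CC(C)(C)[Si](OC[C@]1(C)O[C@@H]1CC/C(C)=C/CCC(=O)CC(=O)OCC=C)(c1ccccc1)c1ccccc1 | intermediate
12 | ring-A cyclohexyl cation (C10 carbocation after closure of ring A; the C3 oxygen, tin-bound in the flask, is drawn as OH; not isolated) | C[C+]1CC[C@@H](O)[C@@](C)(CO[Si](c2ccccc2)(c2ccccc2)C(C)(C)C)[C@H]1CCC(=O)CC(=O)OCC=C | intermediate
13 | prop-2-en-1-yl (1S,4aS,5R,6R,8aR)-5-({[tert-butyl(diphenyl)silyl]oxy}methyl)-6-hydroxy-5,8a-dimethyl-2-oxodecahydronaphthalene-1-carboxylate (trans-decalin; C1 epimerisable, drawn with the ester equatorial) | C=CCOC(=O)[C@H]1[C@]2(C)CC[C@@H](O)[C@@](C)(CO[Si](c3ccccc3)(c3ccccc3)C(C)(C)C)[C@H]2CCC1=O | intermediate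
14 | prop-2-en-1-yl (1S,4aS,5R,6R,8aR)-5-({[tert-butyl(diphenyl)silyl]oxy}methyl)-6-[(1H-imidazol-1-ylcarbonothioyl)oxy]-5,8a-dimethyl-2-oxodecahydronaphthalene-1-carboxylate | C=CCOC(=O)[C@H]1[C@]2(C)CC[C@@H](OC(=S)n3ccnc3)[C@@](C)(CO[Si](c3ccccc3)(c3ccccc3)C(C)(C)C)[C@H]2CCC1=O | intermediate
15 | prop-2-en-1-yl (1S,4aS,5R,8aR)-5-({[tert-butyl(diphenyl)silyl]oxy}methyl)-5,8a-dimethyl-2-oxodecahydronaphthalene-1-carboxylate | C=CCOC(=O)[C@H]1[C@]2(C)CCC[C@@](C)(CO[Si](c3ccccc3)(c3ccccc3)C(C)(C)C)[C@H]2CCC1=O | intermediate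
16 | (1R,4aS,5R,8aR)-5-({[tert-butyl(diphenyl)silyl]oxy}methyl)-5,8a-dimethyl-1-(prop-2-en-1-yl)octahydronaphthalen-2(1H)-one (allyl group axial, trans to the angular methyl) | C=CC[C@@H]1[C@]2(C)CCC[C@@](C)(CO[Si](c3ccccc3)(c3ccccc3)C(C)(C)C)[C@H]2CCC1=O | intermediate
17 | (1R,2R,4aS,5R,8aR)-5-({[tert-butyl(diphenyl)silyl]oxy}methyl)-5,8a-dimethyl-1-(prop-2-en-1-yl)octahydro-1H-spiro[naphthalene-2,2'-oxirane] (epoxide oxygen axial, cis to the angular methyl) | C=CC[C@@H]1[C@]2(C)CCC[C@@](C)(CO[Si](c3ccccc3)(c3ccccc3)C(C)(C)C)[C@H]2CC[C@@]1(C3)O3 | intermediate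
18 | (1R,2R,4aS,5R,8aR)-5-({[tert-butyl(diphenyl)silyl]oxy}methyl)-2,5,8a-trimethyl-1-(prop-2-en-1-yl)decahydronaphthalen-2-ol | C=CC[C@@H]1[C@]2(C)CCC[C@@](C)(CO[Si](c3ccccc3)(c3ccccc3)C(C)(C)C)[C@H]2CC[C@@]1(C)O | intermediate
19 | secondary ozonide of 18 (3-substituted 1,2,4-trioxolane, mixture at the ring carbon, not isolated) | C1OC(C[C@@H]2[C@]3(C)CCC[C@@](C)(CO[Si](c4ccccc4)(c4ccccc4)C(C)(C)C)[C@H]3CC[C@@]2(C)O)OO1 | intermediate
20 | (1R,2R,4aS,5R,8aR)-5-({[tert-butyl(diphenyl)silyl]oxy}methyl)-1-(2-hydroxyethyl)-2,5,8a-trimethyldecahydronaphthalen-2-ol | OCC[C@@H]1[C@]2(C)CCC[C@@](C)(CO[Si](c3ccccc3)(c3ccccc3)C(C)(C)C)[C@H]2CC[C@@]1(C)O | intermediate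
21 | (1R,2R,4aS,5R,8aR)-5-({[tert-butyl(diphenyl)silyl]oxy}methyl)-1-(2-iodoethyl)-2,5,8a-trimethyldecahydronaphthalen-2-ol | ICC[C@@H]1[C@]2(C)CCC[C@@](C)(CO[Si](c3ccccc3)(c3ccccc3)C(C)(C)C)[C@H]2CC[C@@]1(C)O | intermediate
22 | chloroprene, 2-chlorobuta-1,3-diene | C=CC(Cl)=C | starting material
23 | 2-(buta-1,3-dienyl)magnesium chloride (not isolated) | C=CC(=C)[Mg]Cl | intermediate
24 | (1R,2R,4aS,5R,8aR)-5-({[tert-butyl(diphenyl)silyl]oxy}methyl)-2,5,8a-trimethyl-1-(3-methylidenepent-4-en-1-yl)decahydronaphthalen-2-ol | C=CC(=C)CC[C@@H]1[C@]2(C)CCC[C@@](C)(CO[Si](c3ccccc3)(c3ccccc3)C(C)(C)C)[C@H]2CC[C@@]1(C)O | intermediate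
25 | (1R,2R,4aS,5R,8aR)-5-(hydroxymethyl)-2,5,8a-trimethyl-1-(3-methylidenepent-4-en-1-yl)decahydronaphthalen-2-ol | C=CC(=C)CC[C@@H]1[C@]2(C)CCC[C@@](C)(CO)[C@H]2CC[C@@]1(C)O | intermediate
26 | [(1R,4aR,5R,6R,8aS)-6-hydroxy-1,4a,6-trimethyl-5-(3-methylidenepent-4-en-1-yl)decahydronaphthalen-1-yl]methyl bromoacetate | C=CC(=C)CC[C@@H]1[C@]2(C)CCC[C@@](C)(COC(=O)CBr)[C@H]2CC[C@@]1(C)O | intermediate
27 | [(1R,4aR,5R,6R,8aS)-6-hydroxy-1,4a,6-trimethyl-5-(3-methylidenepent-4-en-1-yl)decahydronaphthalen-1-yl]methyl (diphenoxyphosphoryl)acetate | C=CC(=C)CC[C@@H]1[C@]2(C)CCC[C@@](C)(COC(=O)CP(=O)(Oc3ccccc3)Oc3ccccc3)[C@H]2CC[C@@]1(C)O | intermediate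
28 | 4-[(tert-butyldimethylsilyl)oxy]benzaldehyde | CC(C)(C)[Si](C)(C)Oc1ccc(C=O)cc1 | starting material
29 | [(1R,4aR,5R,6R,8aS)-6-hydroxy-1,4a,6-trimethyl-5-(3-methylidenepent-4-en-1-yl)decahydronaphthalen-1-yl]methyl (2Z)-3-{4-[(tert-butyldimethylsilyl)oxy]phenyl}prop-2-enoate | C=CC(=C)CC[C@@H]1[C@]2(C)CCC[C@@](C)(COC(=O)/C=C\c3ccc(O[Si](C)(C)C(C)(C)C)cc3)[C@H]2CC[C@@]1(C)O | intermediate
30 | CNP0197278.6, [(1R,4aR,5R,6R,8aS)-6-hydroxy-1,4a,6-trimethyl-5-(3-methylidenepent-4-en-1-yl)decahydronaphthalen-1-yl]methyl (2Z)-3-(4-hydroxyphenyl)prop-2-enoate | C=CC(=C)CC[C@@H]1[C@]2(C)CCC[C@@](C)(COC(=O)/C=C\c3ccc(O)cc3)[C@H]2CC[C@@]1(C)O | target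

**Step count**
Total step count: 20. Longest linear sequence: 20 steps (1 to 30); compounds 4, 9, 22 and 28 enter as purchased building blocks.

**Steps most likely to fail**

Step 7. The silyloxymethyl group makes C4 less willing to ionise, so opening of the oxirane by chloride or a 1,2-hydride shift may outrun attack by the C5=C10 alkene. The cascade may also stop after ring A by proton loss from the C10 cation, the enol may be captured through oxygen, and part of the material may fold with ring A as a boat. The fallback sets out from compound 11. O-Silylation (NaH, t-BuMe2SiCl, THF, 0 °C) should give the silyl enol ether prop-2-en-1-yl (2Z,6E)-3-[(tert-butyldimethylsilyl)oxy]-9-[(2R,3S)-3-({[tert-butyl(diphenyl)silyl]oxy}methyl)-3-methyloxiran-2-yl]-7-methylnona-2,6-dienoate F1. This is cyclised with MeAlCl2 in CH2Cl2 at −78 °C, an oxirane-initiated cyclisation with a pre-formed silyl enol ether as terminator under proton-scavenging conditions. Aqueous work-up removes the enol silyl group and the route is rejoined at compound 13.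

Step 11. Addition of the stabilised ylide to a ketone flanked by an axial allyl group and a syn-axial methyl may be slow, and competing enolisation toward C9 would erase the axial configuration set in step 10. The fallback sets out from compound 16 and adds the methyl group directly as the organocerium reagent (MeMgBr, CeCl3, THF, −78 °C). This nucleophile is barely basic, and attack anti to the syn-axial C10 methyl should again place the hydroxyl axial. The route is rejoined at compound 18 with compound 17 by-passed; no compound outside the list is formed (F0).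

Step 15. The dienyl Grignard reagent may form incompletely or polymerise, the iodide may undergo halogen–metal exchange or elimination, and the C8 alkoxide may displace iodide. The fallback sets out from compound 18 and keeps all three allyl carbons, so steps 13 to 15 are not needed. Hydroboration–oxidation (9-BBN, THF; NaOH, H2O2) should give the primary alcohol (1R,2R,4aS,5R,8aR)-5-({[tert-butyl(diphenyl)silyl]oxy}methyl)-1-(3-hydroxypropyl)-2,5,8a-trimethyldecahydronaphthalen-2-ol F2. Dess–Martin oxidation should give the aldehyde 3-[(1R,2R,4aS,5R,8aR)-5-({[tert-butyl(diphenyl)silyl]oxy}methyl)-2-hydroxy-2,5,8a-trimethyldecahydronaphthalen-1-yl]propanal F3. Ohira–Bestmann homologation (dimethyl (1-diazo-2-oxopropyl)phosphonate, K2CO3, MeOH) should give the terminal alkyne (1R,2R,4aS,5R,8aR)-1-(but-3-yn-1-yl)-5-({[tert-butyl(diphenyl)silyl]oxy}methyl)-2,5,8a-trimethyldecahydronaphthalen-2-ol F4. Enyne cross-metathesis with ethylene (second-generation Grubbs catalyst, CH2Cl2, 1 atm) should then give the 2-substituted butadiene, and the route is rejoined at compound 24.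

**Further compounds**
F1 | step 7 | prop-2-en-1-yl (2Z,6E)-3-[(tert-butyldimethylsilyl)oxy]-9-[(2R,3S)-3-({[tert-butyl(diphenyl)silyl]oxy}methyl)-3-methyloxiran-2-yl]-7-methylnona-2,6-dienoate | CC(C)(C)[Si](OC[C@]1(C)O[C@@H]1CC/C(C)=C/CC/C(O[Si](C)(C)C(C)(C)C)=C/C(=O)OCC=C)(c1ccccc1)c1ccccc1
F0 | step 11 | none | none
F2 | step 15 | (1R,2R,4aS,5R,8aR)-5-({[tert-butyl(diphenyl)silyl]oxy}methyl)-1-(3-hydroxypropyl)-2,5,8a-trimethyldecahydronaphthalen-2-ol | OCCC[C@@H]1[C@]2(C)CCC[C@@](C)(CO[Si](c3ccccc3)(c3ccccc3)C(C)(C)C)[C@H]2CC[C@@]1(C)O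
F3 | step 15 | 3-[(1R,2R,4aS,5R,8aR)-5-({[tert-butyl(diphenyl)silyl]oxy}methyl)-2-hydroxy-2,5,8a-trimethyldecahydronaphthalen-1-yl]propanal | O=CCC[C@@H]1[C@]2(C)CCC[C@@](C)(CO[Si](c3ccccc3)(c3ccccc3)C(C)(C)C)[C@H]2CC[C@@]1(C)O
F4 | step 15 | (1R,2R,4aS,5R,8aR)-1-(but-3-yn-1-yl)-5-({[tert-butyl(diphenyl)silyl]oxy}methyl)-2,5,8a-trimethyldecahydronaphthalen-2-ol | C#CCC[C@@H]1[C@]2(C)CCC[C@@](C)(CO[Si](c3ccccc3)(c3ccccc3)C(C)(C)C)[C@H]2CC[C@@]1(C)O
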